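**Retrosynthetic overview**

1. Target 26 ⇐ tetraol 25 (hydroxyl-directed epoxidation of the only alkene left) ⇐ ketone 23 (equatorial methyl addition, desilylation).
2. Key step (step 15): 23 ⇐ open-chain diepoxy silyl enol ether 22 that already carries the finished hydroazulene; one Me3SiOTf-triggered epoxonium cascade closes the oxepane and the cyclohexanone together.
3. 22 ⇐ allyl-hydroazulene 15 + diepoxy vinyl ketone 20 (cross-metathesis, then 1,4-hydrosilylation); 20 ⇐ (E)-geranylacetone 16 (Shi epoxidation).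
4. 15 ⇐ bicyclic 1,3-dione 10 (Stork–Danheiser allylation, CBS reduction); the seven-membered ring of 10 is closed onto a cyclopentene oxide by its own β-diketone dianion.
5. Ring order: cyclopentane (RCM of (S)-linalool 1; Ireland–Claisen relays its stereocentre) → cycloheptane → oxepane + cyclohexane (cascade) → oxirane.

Assumption: (S)-(+)-linalool of high ee and (E)-geranylacetone are bought as such; hydroazulene locants in the names are C1 (carbinol), C3a, C4 (gem-dimethyl), C5–C8, C8a.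

**Route**

Step 1
Reactants: 1 (S)-linalool, (3S)-3,7-dimethylocta-1,6-dien-3-ol
Product: 3 (1S)-1-methylcyclopent-2-en-1-yl 2-methylpropanoate, via cyclopentenol 2 (not isolated)
Conditions: second-generation Grubbs catalyst RuCl2(=CHPh)(H2IMes)(PCy3) (0.2 mol %), neat, 45 °C; then THF, n-BuLi, −78 °C; i-PrCOCl, −78 → 0 °C
Reagents that add atoms: isobutyryl chloride, CC(C)C(Cl)=O
Why: Ring-closing metathesis of the 1,6-diene (loss of isobutene) leaves the carbinol stereocentre untouched, and the volatile tertiary allylic alcohol is O-acylated in the same flask through its lithium alkoxide.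

Step 2
Reactants: 3 (1S)-1-methylcyclopent-2-en-1-yl 2-methylpropanoate
Product: 6 2-methyl-2-[(1R)-3-methylcyclopent-2-en-1-yl]propanoic acid, via silyl ketene acetal 4 (not isolated), via trimethylsilyl ester 5 (not isolated)
Conditions: LiN(i-Pr)2, THF–DMPU, −78 °C; Me3SiCl, −78 → 60 °C; then 1 M HCl
Reagents that add atoms: none
Why: Ireland–Claisen rearrangement: the [3,3] shift is suprafacial on the cyclopentenyl unit, so the C–O stereocentre of 3 is relayed to the new C–C bond (future C3a, R) while the gem-dimethyl quaternary carbon (future C4) is made.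

Step 3
Reactants: 6 2-methyl-2-[(1R)-3-methylcyclopent-2-en-1-yl]propanoic acid
Product: 7 2-methyl-2-[(1R)-3-methylcyclopent-2-en-1-yl]pentan-3-one
Conditions: EtLi (2.5 equiv), Et2O, 0 → 25 °C; aq. NH4Cl
Reagents that add atoms: ethyllithium, [Li]CC
Why: Ketone synthesis from a carboxylic acid and an organolithium: the dilithium gem-diolate of the hindered acid stops at the ketone stage until work-up.

Step 4
Reactants: 7 2-methyl-2-[(1R)-3-methylcyclopent-2-en-1-yl]pentan-3-one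
Product: 8 2-methyl-2-[(1S,2S,5R)-5-methyl-6-oxabicyclo[3.1.0]hexan-2-yl]pentan-3-one
Conditions: mCPBA, NaHCO3, CH2Cl2, 0 °C
Reagents that add atoms: 3-chloroperoxybenzoic acid, OOC(=O)c1cccc(Cl)c1
Why: Prilezhaev epoxidation of the trisubstituted alkene from the face opposite the bulky tertiary-alkyl group on the neighbouring ring carbon, which fixes the configuration of the future C1 oxygen (R).

Step 5
Reactants: 8 2-methyl-2-[(1S,2S,5R)-5-methyl-6-oxabicyclo[3.1.0]hexan-2-yl]pentan-3-one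
Product: 9 3,5-dimethyl-5-[(1S,2S,5R)-5-methyl-6-oxabicyclo[3.1.0]hexan-2-yl]hexane-2,4-dione (C3 epimers, partly enolised)
Conditions: LiN(SiMe3)2 (2.2 equiv), toluene–THF, −78 °C; AcCl, −78 °C; AcOH
Reagents that add atoms: acetyl chloride, CC(Cl)=O
Why: Claisen-type C-acylation of the lithium enolate; the ketone can enolise only toward the ethyl group because its other α-carbon is quaternary.

Step 6
Reactants: 9 epoxy β-diketone
Product: 10 (1R,3aR,8aR)-1-hydroxy-1,4,4,6-tetramethyloctahydroazulene-5,7-dione (cis-fused, C6 epimers)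
Conditions: LiN(i-Pr)2 (2.3 equiv), THF, −78 → 25 °C; aq. NH4Cl
Reagents that add atoms: none
Why: Proposed new method: the terminal carbanion of the β-diketone dianion (Hauser dianion) sits on the ring face opposite the oxirane oxygen and can reach only the secondary oxirane carbon, so a 7-exo-tet SN2 opening with inversion gives the cis-fused seven-membered ring (C8a R) and frees the C1 alkoxide trans to the new bond; the closest known chemistry is γ-alkylation of β-dicarbonyl dianions by epoxides and Stork-type intramolecular epoxide opening by enolates.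

Step 7
Reactants: 10 bicyclic 1,3-dione
Product: 11 (1R,3aR,8aR)-1-hydroxy-7-methoxy-1,4,4,6-tetramethyl-2,3,3a,4,8,8a-hexahydroazulen-5(1H)-one
Conditions: HC(OMe)3, MeOH, TsOH (cat.), 25 °C
Reagents that add atoms: trimethyl orthoformate, COC(OC)OC
Why: Acid-catalysed enol ether (vinylogous ester) formation under thermodynamic control occurs at the carbonyl remote from the gem-dimethyl carbon, as with 4,4-dimethylcyclohexane-1,3-dione.

Step 8
Reactants: 11 vinylogous methyl ester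
Product: 13 (1R,3aR,8aR)-1-hydroxy-1,4,4,6-tetramethyl-5-(prop-2-en-1-yl)-2,3,3a,4,8,8a-hexahydroazulen-7(1H)-one, via carbinol adduct 12 (not isolated)
Conditions: allylMgBr (3 equiv), THF, −78 → 0 °C; then 1 M HCl, THF, 25 °C
Reagents that add atoms: allylmagnesium bromide, C=CC[Mg]Br; water, O
Why: Stork–Danheiser alkylative enone transposition: 1,2-addition to the vinylogous ester carbonyl, then acid hydrolysis and dehydration, give the tetrasubstituted enone with the carbonyl at C7 and the linker carbon on C5.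

Step 9
Reactants: 13 allyl enone
Product: 14 (1R,3aR,7R,8aR)-1,4,4,6-tetramethyl-5-(prop-2-en-1-yl)-1,2,3,3a,4,7,8,8a-octahydroazulene-1,7-diol
Conditions: (S)-2-methyl-CBS-oxazaborolidine (20 mol %), catecholborane, toluene, −78 °C; then MeOH, aq. NaOH
Reagents that add atoms: none
Why: Corey–Bakshi–Shibata reduction: with the α-methyl alkenyl carbon as the large group, the (S)-catalyst delivers hydride under catalyst control to give the 7R allylic alcohol.

Step 10
Reactants: 14 allylic diol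
Product: 15 (1R,3aR,7R,8aR)-1,4,4,6-tetramethyl-5-(prop-2-en-1-yl)-1,7-bis(triethylsilyloxy)-1,2,3,3a,4,7,8,8a-octahydroazulene
Conditions: Et3SiOTf, 2,6-lutidine, CH2Cl2, −78 → 0 °C
Reagents that add atoms: triethylsilyl trifluoromethanesulfonate, CC[Si](CC)(CC)OS(=O)(=O)C(F)(F)F
Why: Silyl ether formation with the silyl triflate covers both the tertiary and the allylic secondary hydroxyl so that neither is free in the Lewis-acid step.

Step 11
Reactants: 16 (E)-geranylacetone, (5E)-6,10-dimethylundeca-5,9-dien-2-one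
Product: 17 (5R,6R,9R)-5,6:9,10-diepoxy-6,10-dimethylundecan-2-one
Conditions: Shi ketone from D-fructose (0.6 equiv), KHSO5 (as Oxone, 2KHSO5·KHSO4·K2SO4), K2CO3, Bu4NHSO4, pH 10.5 buffer, MeCN–CH2(OMe)2–H2O, 0 °C
Reagents that add atoms: potassium peroxymonosulfate, [K+].[O-]S(=O)(=O)OO
Why: Shi asymmetric epoxidation: the chiral dioxirane attacks both trisubstituted alkenes through the same spiro transition state and sets all three oxirane stereocentres (R).

Step 12
Reactants: 17 diepoxy methyl ketone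
Product: 20 (6R,7R,10R)-6,7:10,11-diepoxy-7,11-dimethyldodec-1-en-3-one, via Mannich base 18 (not isolated), via methiodide 19 (not isolated)
Conditions: LiN(i-Pr)2, THF, −78 °C; Me2N=CH2+ I−, −78 → 25 °C; then MeI, CH2Cl2, 25 °C; then aq. NaHCO3, 25 °C
Reagents that add atoms: N,N-dimethylmethyleneiminium iodide, C[N+](C)=C.[I-]
Why: Mannich reaction of the kinetic methyl-side enolate with Eschenmoser's salt, then quaternisation and Hofmann-type E1cB elimination, gives the vinyl ketone without touching the oxiranes.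

Step 13
Reactants: 15 bis(triethylsilyl) allyl-hydroazulene; 20 diepoxy vinyl ketone
Product: 21 (2E,7R,8R,11R)-7,8:11,12-diepoxy-8,12-dimethyl-1-[bis(triethylsilyloxy)hydroazulen-5-yl]tridec-2-en-4-one (full name in the list)
Conditions: second-generation Hoveyda–Grubbs catalyst RuCl2(H2IMes)(=CH-C6H4-2-O-i-Pr) (7 mol %), 20 (3 equiv), 1,4-benzoquinone (10 mol %), CH2Cl2, 40 °C
Reagents that add atoms: none
Why: Olefin cross-metathesis between a terminal alkene and an electron-poor vinyl ketone gives the E-enone selectively and joins the two halves in the two-carbon linker.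

Step 14
Reactants: 21 C30 (E)-enone
Product: 22 (3Z)-4-triethylsilyloxy enol ether of 21 (full name in the list)
Conditions: RhCl(PPh3)3 (3 mol %), Et3SiH, benzene, 50 °C
Reagents that add atoms: triethylsilane, CC[SiH](CC)CC
Why: Rhodium-catalysed 1,4-hydrosilylation of the disubstituted enone gives the Z silyl enol ether regiospecifically on the linker side of the ketone, which direct enolisation could not do.

Step 15
Reactants: 22 C30 diepoxy silyl enol ether
Product: 23 (3R,5aR,6R,9aR)-6-[2-(hydroazulen-5-yl)ethyl]-2,2,5a-trimethyl-3-(trimethylsilyloxy)octahydro-1-benzoxepin-7(2H)-one (full name in the list)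
Conditions: Me3SiOTf (1.3 equiv), 2,6-di-tert-butyl-4-methylpyridine (1.5 equiv), CH2Cl2 (2 mM), −78 °C; aq. NaHCO3
Reagents that add atoms: trimethylsilyl trifluoromethanesulfonate, C[Si](C)(C)OS(=O)(=O)C(F)(F)F
Why: Epoxide-opening cascade (tandem oxa- and carbacyclization of a diepoxy enol silane): the silyl-activated terminal oxirane is opened at its tertiary carbon by the internal oxirane oxygen (7-endo), and the resulting epoxonium ion is opened at its tertiary carbon with inversion by the enol silane through a chair transition state, so C3 and C9a keep the oxirane configuration while C5a (R) and C6 (R, equatorial chain) are set.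

Step 16
Reactants: 23 tetracyclic ketone
Product: 25 (3R,5aR,6R,7S,9aR)-6-{2-[(1R,3aR,7R,8aR)-1,7-dihydroxy-1,4,4,6-tetramethyl-1,2,3,3a,4,7,8,8a-octahydroazulen-5-yl]ethyl}-2,2,5a,7-tetramethyldecahydro-1-benzoxepine-3,7-diol, via silylated carbinol 24 (not isolated)
Conditions: MeLi, CeCl3, THF, −78 °C; then Bu4NF, THF, 25 °C
Reagents that add atoms: methyllithium, [Li]C
Why: Organocerium 1,2-addition: the axial C5a methyl blocks axial approach to the C7 ketone, so methyl enters equatorially and gives the axial tertiary alcohol (7S), and fluoride then removes the three silyl groups.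

Step 17
Reactants: 25 tetraol
Product: 26 target, (3R,5aR,6R,7S,9aR)-6-{2-[(1R,3aR,5S,6R,7R,8aR)-5,6-epoxy-1,7-dihydroxy-1,4,4,6-tetramethyldecahydroazulen-5-yl]ethyl}-2,2,5a,7-tetramethyldecahydro-1-benzoxepine-3,7-diol
Conditions: VO(acac)2 (5 mol %), t-BuOOH, CH2Cl2, 0 → 25 °C
Reagents that add atoms: tert-butyl hydroperoxide, CC(C)(C)OO
Why: Vanadium-catalysed hydroxyl-directed epoxidation (Sharpless–Michaelson): the C7 allylic alkoxide delivers oxygen to its own face of the tetrasubstituted alkene, which is also the convex face of the cis-fused bicycle, giving the (5S,6R)-oxirane cis to the 7-OH.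

**Compound list**

1 | (S)-linalool, (3S)-3,7-dimethylocta-1,6-dien-3-ol | C=C[C@@](C)(O)CCC=C(C)C | starting material
2 | (1S)-1-methylcyclopent-2-en-1-ol | C[C@]1(O)CCC=C1 | intermediate
3 | (1S)-1-methylcyclopent-2-en-1-yl 2-methylpropanoate | C[C@]1(OC(=O)C(C)C)CCC=C1 | intermediate
4 | trimethyl({2-methyl-1-[(1S)-1-methylcyclopent-2-en-1-yl]oxyprop-1-en-1-yl}oxy)silane | C[C@]1(OC(O[Si](C)(C)C)=C(C)C)CCC=C1 | intermediate
5 | trimethylsilyl 2-methyl-2-[(1R)-3-methylcyclopent-2-en-1-yl]propanoate | C[Si](C)(C)OC(=O)C(C)(C)[C@@H]1CCC(C)=C1 | intermediate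
6 | 2-methyl-2-[(1R)-3-methylcyclopent-2-en-1-yl]propanoic acid | OC(=O)C(C)(C)[C@@H]1CCC(C)=C1 | intermediate
7 | 2-methyl-2-[(1R)-3-methylcyclopent-2-en-1-yl]pentan-3-one | CCC(=O)C(C)(C)[C@@H]1CCC(C)=C1 | intermediate
8 | 2-methyl-2-[(1S,2S,5R)-5-methyl-6-oxabicyclo[3.1.0]hexan-2-yl]pentan-3-one | CCC(=O)C(C)(C)[C@@H]1CC[C@@]2(C)O[C@@H]12 | intermediate
9 | 3,5-dimethyl-5-[(1S,2S,5R)-5-methyl-6-oxabicyclo[3.1.0]hexan-2-yl]hexane-2,4-dione (C3 epimers) | CC(=O)C(C)C(=O)C(C)(C)[C@@H]1CC[C@@]2(C)O[C@@H]12 | intermediate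
10 | (1R,3aR,8aR)-1-hydroxy-1,4,4,6-tetramethyloctahydroazulene-5,7-dione (C6 epimers) | O=C1C(C)C(=O)C[C@@H]2[C@@H](CC[C@@]2(C)O)C1(C)C | intermediate
11 | (1R,3aR,8aR)-1-hydroxy-7-methoxy-1,4,4,6-tetramethyl-2,3,3a,4,8,8a-hexahydroazulen-5(1H)-one | O=C1C(C)=C(OC)C[C@@H]2[C@@H](CC[C@@]2(C)O)C1(C)C | intermediate
12 | (1R,3aR,8aR)-7-methoxy-1,4,4,6-tetramethyl-5-(prop-2-en-1-yl)-1,2,3,3a,4,5,8,8a-octahydroazulene-1,5-diol (C5 epimers) | C=CCC1(O)C(C)=C(OC)C[C@@H]2[C@@H](CC[C@@]2(C)O)C1(C)C | intermediate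
13 | (1R,3aR,8aR)-1-hydroxy-1,4,4,6-tetramethyl-5-(prop-2-en-1-yl)-2,3,3a,4,8,8a-hexahydroazulen-7(1H)-one | C=CCC1=C(C)C(=O)C[C@@H]2[C@@H](CC[C@@]2(C)O)C1(C)C | intermediate
14 | (1R,3aR,7R,8aR)-1,4,4,6-tetramethyl-5-(prop-2-en-1-yl)-1,2,3,3a,4,7,8,8a-octahydroazulene-1,7-diol | C=CCC1=C(C)[C@H](O)C[C@@H]2[C@@H](CC[C@@]2(C)O)C1(C)C | intermediate
15 | (1R,3aR,7R,8aR)-1,4,4,6-tetramethyl-5-(prop-2-en-1-yl)-1,7-bis(triethylsilyloxy)-1,2,3,3a,4,7,8,8a-octahydroazulene | C=CCC1=C(C)[C@H](O[Si](CC)(CC)CC)C[C@@H]2[C@@H](CC[C@@]2(C)O[Si](CC)(CC)CC)C1(C)C | intermediate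
16 | (E)-geranylacetone, (5E)-6,10-dimethylundeca-5,9-dien-2-one | CC(=O)CC/C=C(\C)CCC=C(C)C | starting material
17 | (5R,6R,9R)-5,6:9,10-diepoxy-6,10-dimethylundecan-2-one | CC(=O)CC[C@H]1O[C@]1(C)CC[C@H]1OC1(C)C | intermediate
18 | (6R,7R,10R)-1-(dimethylamino)-6,7:10,11-diepoxy-7,11-dimethyldodecan-3-one | CN(C)CCC(=O)CC[C@H]1O[C@]1(C)CC[C@H]1OC1(C)C | intermediate
19 | (6R,7R,10R)-6,7:10,11-diepoxy-N,N,N,7,11-pentamethyl-3-oxododecan-1-aminium iodide | C[N+](C)(C)CCC(=O)CC[C@H]1O[C@]1(C)CC[C@H]1OC1(C)C.[I-] | intermediate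
20 | (6R,7R,10R)-6,7:10,11-diepoxy-7,11-dimethyldodec-1-en-3-one | C=CC(=O)CC[C@H]1O[C@]1(C)CC[C@H]1OC1(C)C | intermediate
21 | (2E,7R,8R,11R)-7,8:11,12-diepoxy-8,12-dimethyl-1-[(1R,3aR,7R,8aR)-1,4,4,6-tetramethyl-1,7-bis(triethylsilyloxy)-1,2,3,3a,4,7,8,8a-octahydroazulen-5-yl]tridec-2-en-4-one | O=C(CC[C@H]1O[C@]1(C)CC[C@H]1OC1(C)C)/C=C/CC1=C(C)[C@H](O[Si](CC)(CC)CC)C[C@@H]2[C@@H](CC[C@@]2(C)O[Si](CC)(CC)CC)C1(C)C | intermediate
22 | triethyl{[(3Z,7R,8R,11R)-7,8:11,12-diepoxy-8,12-dimethyl-1-[(1R,3aR,7R,8aR)-1,4,4,6-tetramethyl-1,7-bis(triethylsilyloxy)-1,2,3,3a,4,7,8,8a-octahydroazulen-5-yl]tridec-3-en-4-yl]oxy}silane | CC[Si](CC)(CC)O/C(CC[C@H]1O[C@]1(C)CC[C@H]1OC1(C)C)=C\CCC1=C(C)[C@H](O[Si](CC)(CC)CC)C[C@@H]2[C@@H](CC[C@@]2(C)O[Si](CC)(CC)CC)C1(C)C | intermediate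
23 | (3R,5aR,6R,9aR)-2,2,5a-trimethyl-6-{2-[(1R,3aR,7R,8aR)-1,4,4,6-tetramethyl-1,7-bis(triethylsilyloxy)-1,2,3,3a,4,7,8,8a-octahydroazulen-5-yl]ethyl}-3-(trimethylsilyloxy)octahydro-1-benzoxepin-7(2H)-one | CC1(C)O[C@@H]2CCC(=O)[C@H](CCC3=C(C)[C@H](O[Si](CC)(CC)CC)C[C@@H]4[C@@H](CC[C@@]4(C)O[Si](CC)(CC)CC)C3(C)C)[C@@]2(C)CC[C@H]1O[Si](C)(C)C | intermediate
24 | (3R,5aR,6R,7S,9aR)-2,2,5a,7-tetramethyl-6-{2-[(1R,3aR,7R,8aR)-1,4,4,6-tetramethyl-1,7-bis(triethylsilyloxy)-1,2,3,3a,4,7,8,8a-octahydroazulen-5-yl]ethyl}-3-(trimethylsilyloxy)decahydro-1-benzoxepin-7-ol | CC1(C)O[C@@H]2CC[C@](C)(O)[C@H](CCC3=C(C)[C@H](O[Si](CC)(CC)CC)C[C@@H]4[C@@H](CC[C@@]4(C)O[Si](CC)(CC)CC)C3(C)C)[C@@]2(C)CC[C@H]1O[Si](C)(C)C | intermediate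
25 | (3R,5aR,6R,7S,9aR)-6-{2-[(1R,3aR,7R,8aR)-1,7-dihydroxy-1,4,4,6-tetramethyl-1,2,3,3a,4,7,8,8a-octahydroazulen-5-yl]ethyl}-2,2,5a,7-tetramethyldecahydro-1-benzoxepine-3,7-diol | CC1(C)O[C@@H]2CC[C@](C)(O)[C@H](CCC3=C(C)[C@H](O)C[C@@H]4[C@@H](CC[C@@]4(C)O)C3(C)C)[C@@]2(C)CC[C@H]1O | intermediate
26 | (3R,5aR,6R,7S,9aR)-6-{2-[(1R,3aR,5S,6R,7R,8aR)-5,6-epoxy-1,7-dihydroxy-1,4,4,6-tetramethyldecahydroazulen-5-yl]ethyl}-2,2,5a,7-tetramethyldecahydro-1-benzoxepine-3,7-diol (CNP0203623.2) | CC1(C)O[C@@H]2CC[C@](C)(O)[C@H](CC[C@@]34O[C@]3(C)[C@H](O)C[C@@H]3[C@@H](CC[C@@]3(C)O)C4(C)C)[C@@]2(C)CC[C@H]1O | target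

**Totals**

Total step count: 17. Longest linear sequence: 15 steps (steps 1–10 and 13–17, from (S)-linalool); the geranylacetone branch is 2 steps (11, 12).

**Three steps most likely to fail, each with one fallback**

Step 6 (seven-membered ring closure by the dianion). It may lose to O-alkylation, to five-membered closure through the central carbon, or to base-induced oxirane isomerisation. The fallback sets out from 8 and comes back to the route at 13. The two-carbon unit is brought in from outside by a small linear nucleophile and the ring is closed by carbonyl condensation instead. LiC≡CSiMe3/BF3·OEt2 (THF, −78 °C) opens the oxirane of 8 at its secondary carbon to give 2-methyl-2-[(1R,2S,3R)-3-hydroxy-3-methyl-2-(trimethylsilylethynyl)cyclopentyl]pentan-3-one F1. K2CO3/MeOH, then dicyclohexylborane followed by NaBO3, turn the alkyne into 2-[(1R,2R,5R)-2-hydroxy-2-methyl-5-(2-methyl-3-oxopentan-2-yl)cyclopentyl]acetaldehyde F2. Intramolecular aldol condensation (KOH, MeOH) closes the ring to (1R,3aR,8aR)-1-hydroxy-1,4,4,6-tetramethyl-2,3,3a,4,8,8a-hexahydroazulen-5(1H)-one F3. AllylMgBr adds 1,2 to give (1R,3aR,8aR)-1,4,4,6-tetramethyl-5-(prop-2-en-1-yl)-1,2,3,3a,4,5,8,8a-octahydroazulene-1,5-diol F4, and Dauben–Michno oxidative transposition with pyridinium chlorochromate, C5H5NH[CrO3Cl], gives 13.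

Step 13 (cross-metathesis of the allyl group next to a tetrasubstituted alkene with a polymerisable vinyl ketone). The fallback sets out from 15 and 17 and comes back at 21, making the same enone by olefination. Lemieux–Johnson cleavage (OsO4 cat., NaIO4, 2,6-lutidine, dioxane–H2O) of the terminal alkene of 15 gives [(1R,3aR,7R,8aR)-1,4,4,6-tetramethyl-1,7-bis(triethylsilyloxy)-1,2,3,3a,4,7,8,8a-octahydroazulen-5-yl]acetaldehyde F5. Methyl ketone 17 is turned by LiN(i-Pr)2/ClP(O)(OEt)2 and a second equivalent of LiN(i-Pr)2 (enol phosphate to β-ketophosphonate 1,3-phosphorus shift) into diethyl [(5R,6R,9R)-5,6:9,10-diepoxy-6,10-dimethyl-2-oxoundecyl]phosphonate F6. Horner–Wadsworth–Emmons olefination of F5 with F6 (Ba(OH)2, wet THF) gives 21.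

Step 15 (the cascade on the fully assembled substrate). The electron-rich tetrasubstituted alkene and the allylic silyl ether of the hydroazulene may interfere, or the oxacyclization may not be followed by C–C closure. The fallback sets out from 20 (and uses 11) and comes back at 25: the cascade is run on the left fragment alone and the hydroazulene is attached afterwards.
- Cross-metathesis of 20 with allyl tert-butyldimethylsilyl ether (second-generation Hoveyda–Grubbs catalyst) gives (2E,7R,8R,11R)-1-(tert-butyldimethylsilyloxy)-7,8:11,12-diepoxy-8,12-dimethyltridec-2-en-4-one F7.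
- RhCl(PPh3)3/Et3SiH gives its (3Z)-4-triethylsilyloxy enol ether F8.
- The Me3SiOTf cascade, now on the substrate type for which it is established, gives (3R,5aR,6R,9aR)-6-[2-(tert-butyldimethylsilyloxy)ethyl]-2,2,5a-trimethyl-3-(trimethylsilyloxy)octahydro-1-benzoxepin-7(2H)-one F9.
- MeLi/CeCl3, then Bu4NF, give (3R,5aR,6R,7S,9aR)-6-(2-hydroxyethyl)-2,2,5a,7-tetramethyldecahydro-1-benzoxepine-3,7-diol F10.
- I2/PPh3/imidazole converts the primary alcohol into (3R,5aR,6R,7S,9aR)-6-(2-iodoethyl)-2,2,5a,7-tetramethyldecahydro-1-benzoxepine-3,7-diol F11.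
- F11 (2 MeLi, then 2 t-BuLi, −78 °C) is added to the lithium alkoxide of 11, and 1 M HCl gives, by the same Stork–Danheiser transposition, (3R,5aR,6R,7S,9aR)-6-{2-[(1R,3aR,8aR)-1-hydroxy-1,4,4,6-tetramethyl-7-oxo-1,2,3,3a,4,7,8,8a-octahydroazulen-5-yl]ethyl}-2,2,5a,7-tetramethyldecahydro-1-benzoxepine-3,7-diol F12.
- (S)-CBS reduction of F12 gives 25.

**Further compounds**

F1 | step 6 | 2-methyl-2-[(1R,2S,3R)-3-hydroxy-3-methyl-2-(trimethylsilylethynyl)cyclopentyl]pentan-3-one | C[Si](C)(C)C#C[C@@H]1[C@@H](CC[C@@]1(C)O)C(C)(C)C(=O)CC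
F2 | step 6 | 2-[(1R,2R,5R)-2-hydroxy-2-methyl-5-(2-methyl-3-oxopentan-2-yl)cyclopentyl]acetaldehyde | O=CC[C@@H]1[C@@H](CC[C@@]1(C)O)C(C)(C)C(=O)CC
F3 | step 6 | (1R,3aR,8aR)-1-hydroxy-1,4,4,6-tetramethyl-2,3,3a,4,8,8a-hexahydroazulen-5(1H)-one | O=C1C(C)=CC[C@@H]2[C@@H](CC[C@@]2(C)O)C1(C)C
F4 | step 6 | (1R,3aR,8aR)-1,4,4,6-tetramethyl-5-(prop-2-en-1-yl)-1,2,3,3a,4,5,8,8a-octahydroazulene-1,5-diol (C5 epimers) | C=CCC1(O)C(C)=CC[C@@H]2[C@@H](CC[C@@]2(C)O)C1(C)C
F5 | step 13 | [(1R,3aR,7R,8aR)-1,4,4,6-tetramethyl-1,7-bis(triethylsilyloxy)-1,2,3,3a,4,7,8,8a-octahydroazulen-5-yl]acetaldehyde | O=CCC1=C(C)[C@H](O[Si](CC)(CC)CC)C[C@@H]2[C@@H](CC[C@@]2(C)O[Si](CC)(CC)CC)C1(C)C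
F6 | step 13 | diethyl [(5R,6R,9R)-5,6:9,10-diepoxy-6,10-dimethyl-2-oxoundecyl]phosphonate | CCOP(=O)(OCC)CC(=O)CC[C@H]1O[C@]1(C)CC[C@H]1OC1(C)C
F7 | step 15 | (2E,7R,8R,11R)-1-(tert-butyldimethylsilyloxy)-7,8:11,12-diepoxy-8,12-dimethyltridec-2-en-4-one | O=C(CC[C@H]1O[C@]1(C)CC[C@H]1OC1(C)C)/C=C/CO[Si](C)(C)C(C)(C)C
F8 | step 15 | (3Z,7R,8R,11R)-1-(tert-butyldimethylsilyloxy)-7,8:11,12-diepoxy-8,12-dimethyl-4-(triethylsilyloxy)tridec-3-ene | CC[Si](CC)(CC)O/C(CC[C@H]1O[C@]1(C)CC[C@H]1OC1(C)C)=C\CCO[Si](C)(C)C(C)(C)C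
F9 | step 15 | (3R,5aR,6R,9aR)-6-[2-(tert-butyldimethylsilyloxy)ethyl]-2,2,5a-trimethyl-3-(trimethylsilyloxy)octahydro-1-benzoxepin-7(2H)-one | CC1(C)O[C@@H]2CCC(=O)[C@H](CCO[Si](C)(C)C(C)(C)C)[C@@]2(C)CC[C@H]1O[Si](C)(C)C
F10 | step 15 | (3R,5aR,6R,7S,9aR)-6-(2-hydroxyethyl)-2,2,5a,7-tetramethyldecahydro-1-benzoxepine-3,7-diol | CC1(C)O[C@@H]2CC[C@](C)(O)[C@H](CCO)[C@@]2(C)CC[C@H]1O
F11 | step 15 | (3R,5aR,6R,7S,9aR)-6-(2-iodoethyl)-2,2,5a,7-tetramethyldecahydro-1-benzoxepine-3,7-diol | CC1(C)O[C@@H]2CC[C@](C)(O)[C@H](CCI)[C@@]2(C)CC[C@H]1O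
F12 | step 15 | (3R,5aR,6R,7S,9aR)-6-{2-[(1R,3aR,8aR)-1-hydroxy-1,4,4,6-tetramethyl-7-oxo-1,2,3,3a,4,7,8,8a-octahydroazulen-5-yl]ethyl}-2,2,5a,7-tetramethyldecahydro-1-benzoxepine-3,7-diol | CC1(C)O[C@@H]2CC[C@](C)(O)[C@H](CCC3=C(C)C(=O)C[C@@H]4[C@@H](CC[C@@]4(C)O)C3(C)C)[C@@]2(C)CC[C@H]1O
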